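## Retrosynthetic overview

1. The target comes from a linear bis-chroman by base/NaBH4 reductive opening of one pyran ring through a para-quinone methide. Only the ring whose 2-aryl group carries a para-OH can open, so the flavan ring stays.
2. The bis-chroman comes from hydrogenation of the C3=C4 bond of its 2H-chromene (flavene) half.
3. Key step: one chiral N-triflylphosphoramide turns a bis-carbinol on the resorcinol ring into two o-quinone methides. One closes by oxa-6π electrocyclisation (flavene ring, C2 set). The other adds 3-methoxy-4-vinylphenol by hetero-Diels–Alder reaction (second pyran ring, diarylmethine carbon set).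
4. The bis-carbinol comes from NaBH4 reduction of a chalcone–benzophenone, made by Claisen–Schmidt condensation (5-hydroxy-2-methoxybenzaldehyde) after C5-aroylation of 2,4-dihydroxyacetophenone with 4-hydroxybenzoic acid. The styrene comes from 4-hydroxy-2-methoxybenzaldehyde by Wittig methylenation.
5. Ring order: all four benzene rings are bought; both pyran rings form together in the key step; the non-flavan pyran ring is cut open last.

The phosphoramide enantiomer is chosen to deliver S at the flavene carbon and R at the diarylmethine carbon; the sense at each centre has to be confirmed by experiment.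

## Route

Step 1
Reactants: 1 1-(2,4-dihydroxyphenyl)ethanone (2,4-dihydroxyacetophenone); 2 4-hydroxybenzoic acid
Product: 3 1-[2,4-dihydroxy-5-(4-hydroxybenzoyl)phenyl]ethanone
Conditions: P2O5–CH3SO3H (1:10 w/w), 70 °C; then ice–water
Reagents that add atoms: none
Why: Nencki-type Friedel–Crafts acylation in which the acylium from 2 attacks C5, the unhindered position ortho to one hydroxyl and para to the other (the site that gives 4,6-diacetylresorcinol from 1), and no stereocentre is formed.

Step 2
Reactants: 3 1-[2,4-dihydroxy-5-(4-hydroxybenzoyl)phenyl]ethanone; 4 5-hydroxy-2-methoxybenzaldehyde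
Product: 5 (E)-1-[2,4-dihydroxy-5-(4-hydroxybenzoyl)phenyl]-3-(5-hydroxy-2-methoxyphenyl)prop-2-en-1-one
Conditions: BF3·OEt2 (0.5 equiv), 1,4-dioxane, rt
Reagents that add atoms: none
Why: Lewis-acid Claisen–Schmidt condensation in which only the acetyl group can enolise (the diaryl ketone cannot), the aldehyde is the only electrophile for it, free phenols are tolerated and dehydration gives the E-enone.

Step 3
Reactants: 5 (E)-1-[2,4-dihydroxy-5-(4-hydroxybenzoyl)phenyl]-3-(5-hydroxy-2-methoxyphenyl)prop-2-en-1-one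
Product: 6 4-[(E)-1-hydroxy-3-(5-hydroxy-2-methoxyphenyl)prop-2-enyl]-6-[hydroxy(4-hydroxyphenyl)methyl]benzene-1,3-diol (both carbinol carbons racemic; used crude at once)
Conditions: NaBH4 (6 equiv), THF–EtOH 1:1, 0 °C to rt; pH 7 phosphate buffer, 0 °C
Reagents that add atoms: none
Why: Borohydride 1,2-reduction of both hydrogen-bonded aryl ketones (the 2′-hydroxychalcone reduction that leads to flav-3-enes), and the two carbinol centres are left racemic on purpose because both are erased in step 5.

Step 4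
Reactants: 7 4-hydroxy-2-methoxybenzaldehyde
Product: 8 4-ethenyl-3-methoxyphenol (3-methoxy-4-vinylphenol)
Conditions: CH3PPh3Br (2.5 equiv), KOtBu (3.5 equiv), THF, 0 °C to rt; stored cold over a trace of BHT
Reagents that add atoms: methyltriphenylphosphonium bromide, C[P+](c1ccccc1)(c1ccccc1)c1ccccc1.[Br-]
Why: Wittig methylenation, with excess ylide because the phenoxide takes up one equivalent of base, and no stereocentre is formed.

Step 5
Reactants: 6 4-[(E)-1-hydroxy-3-(5-hydroxy-2-methoxyphenyl)prop-2-enyl]-6-[hydroxy(4-hydroxyphenyl)methyl]benzene-1,3-diol; 8 4-ethenyl-3-methoxyphenol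
Product: 12 (2S,6R,8S)-8-(4-hydroxy-2-methoxyphenyl)-6-(4-hydroxyphenyl)-2-(5-hydroxy-2-methoxyphenyl)-7,8-dihydro-2H,6H-pyrano[3,2-g]chromene (6-aryl and 8-aryl cis), via vinylogous o-quinone methide 9 (not isolated), via flavene benzhydrol 10 (not isolated), via flavene o-quinone methide 11 (not isolated)
Conditions: 3,3′-bis(2,4,6-triisopropylphenyl)-1,1′-binaphthalene-2,2′-diyl N-(trifluoromethylsulfonyl)phosphoramide (10 mol%, the enantiomer that gives 2S,6R), 8 (3 equiv), 4 Å molecular sieves, CHCl3–EtOAc 4:1, −40 °C; then Et3N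
Reagents that add atoms: none
Why: Proposed new method: the chiral acid ionises both o-hydroxybenzylic carbinols; the allylic one gives 9, which closes by oxa-6π electrocyclisation inside the chiral ion pair to the (S)-flavene 10 (closest known type: N-triflylphosphoramide-catalysed cyclisation of o-hydroxyaryl allylic alcohols to 2H-chromenes); the benzhydrol gives 11, which adds the electron-rich styrene 8 in an inverse-demand hetero-Diels–Alder reaction on the face left open by the phosphoramide anion, setting the diarylmethine carbon as R and, through the endo transition state, the cis aryl at C8 (closest known type: [4+2] of o-hydroxybenzhydrol-derived o-quinone methides with styrenes to cis-2,4-diarylchromans under the same catalysts); C8 need not be controlled because step 7 destroys it.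

Step 6
Reactants: 12 (2S,6R,8S)-8-(4-hydroxy-2-methoxyphenyl)-6-(4-hydroxyphenyl)-2-(5-hydroxy-2-methoxyphenyl)-7,8-dihydro-2H,6H-pyrano[3,2-g]chromene
Product: 13 (2S,6R,8S)-8-(4-hydroxy-2-methoxyphenyl)-6-(4-hydroxyphenyl)-2-(5-hydroxy-2-methoxyphenyl)-3,4,7,8-tetrahydro-2H,6H-pyrano[3,2-g]chromene (numbered as 12)
Conditions: H2 (1 atm), Pt/C (5 wt%), EtOAc–EtOH 1:1, rt
Reagents that add atoms: none
Why: Heterogeneous hydrogenation of the cis-disubstituted styrenic C3=C4 bond (the usual flav-3-ene to flavan conversion); Pt is used because it is less prone than Pd to move the double bond to the 4H-chromene, which would erase C2, and neutral conditions leave both benzylic C–O bonds and all stereocentres alone.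

Step 7
Reactants: 13 (2S,6R,8S)-8-(4-hydroxy-2-methoxyphenyl)-6-(4-hydroxyphenyl)-2-(5-hydroxy-2-methoxyphenyl)-3,4,7,8-tetrahydro-2H,6H-pyrano[3,2-g]chromene
Product: 15 4-[(3R)-3-(4-hydroxyphenyl)-3-[(2S)-7-hydroxy-2-(5-hydroxy-2-methoxyphenyl)-3,4-dihydro-2H-chromen-6-yl]propyl]-3-methoxyphenol (CNP0239474.1), via para-quinone methide 14 (not isolated)
Conditions: NaBH4 (10 equiv), NaOH (1 M aq)–EtOH 1:1, 65 °C, argon; then AcOH to pH 6
Reagents that add atoms: none
Why: Base-induced retro-oxa-Michael opening followed by 1,6-hydride reduction: only the C8 aryl has a para-phenoxide that can expel the ring oxygen to give 14 (the pathway by which 4′-hydroxyflavans epimerise in alkali), borohydride reduces the methide carbon to CH2, and the flavan ring (meta-OH, ortho-OMe aryl) cannot form a quinone methide, so the S centre and the R diarylmethine (no leaving group) are kept.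

## Compound list

1 | 1-(2,4-dihydroxyphenyl)ethanone | CC(=O)c1ccc(O)cc1O | starting material
2 | 4-hydroxybenzoic acid | O=C(O)c1ccc(O)cc1 | starting material
3 | 1-[2,4-dihydroxy-5-(4-hydroxybenzoyl)phenyl]ethanone | CC(=O)c1cc(C(=O)c2ccc(O)cc2)c(O)cc1O | intermediate
4 | 5-hydroxy-2-methoxybenzaldehyde | COc1ccc(O)cc1C=O | starting material
5 | (E)-1-[2,4-dihydroxy-5-(4-hydroxybenzoyl)phenyl]-3-(5-hydroxy-2-methoxyphenyl)prop-2-en-1-one | COc1ccc(O)cc1/C=C/C(=O)c1cc(C(=O)c2ccc(O)cc2)c(O)cc1O | intermediate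
6 | 4-[(E)-1-hydroxy-3-(5-hydroxy-2-methoxyphenyl)prop-2-enyl]-6-[hydroxy(4-hydroxyphenyl)methyl]benzene-1,3-diol (carbinol carbons racemic) | COc1ccc(O)cc1/C=C/C(O)c1cc(C(O)c2ccc(O)cc2)c(O)cc1O | intermediate
7 | 4-hydroxy-2-methoxybenzaldehyde | COc1cc(O)ccc1C=O | starting material
8 | 4-ethenyl-3-methoxyphenol | COc1cc(O)ccc1C=C | intermediate
9 | 6-[(E)-3-(5-hydroxy-2-methoxyphenyl)prop-2-enylidene]-3-hydroxy-4-[hydroxy(4-hydroxyphenyl)methyl]cyclohexa-2,4-dien-1-one (not isolated; exocyclic alkene geometry and carbinol carbon undefined) | COc1ccc(O)cc1/C=C/C=C1C=C(C(O)c2ccc(O)cc2)C(O)=CC1=O | intermediate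
10 | (2S)-6-[hydroxy(4-hydroxyphenyl)methyl]-2-(5-hydroxy-2-methoxyphenyl)-2H-chromen-7-ol (not isolated; carbinol carbon racemic) | OC(c1ccc(O)cc1)c1cc2c(cc1O)O[C@H](c1cc(O)ccc1OC)C=C2 | intermediate
11 | (2S)-6-[(4-hydroxyphenyl)methylidene]-2-(5-hydroxy-2-methoxyphenyl)-2H-chromen-7(6H)-one (not isolated; exocyclic alkene geometry undefined) | O=C1C=C2O[C@H](c3cc(O)ccc3OC)C=CC2=CC1=Cc1ccc(O)cc1 | intermediate
12 | (2S,6R,8S)-8-(4-hydroxy-2-methoxyphenyl)-6-(4-hydroxyphenyl)-2-(5-hydroxy-2-methoxyphenyl)-7,8-dihydro-2H,6H-pyrano[3,2-g]chromene | COc1cc(O)ccc1[C@@H]1C[C@H](c2ccc(O)cc2)c2cc3c(cc2O1)O[C@H](c2cc(O)ccc2OC)C=C3 | intermediate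
13 | (2S,6R,8S)-8-(4-hydroxy-2-methoxyphenyl)-6-(4-hydroxyphenyl)-2-(5-hydroxy-2-methoxyphenyl)-3,4,7,8-tetrahydro-2H,6H-pyrano[3,2-g]chromene (numbered as 12) | COc1cc(O)ccc1[C@@H]1C[C@H](c2ccc(O)cc2)c2cc3c(cc2O1)O[C@H](c2cc(O)ccc2OC)CC3 | intermediate
14 | 4-[(3R)-3-(4-hydroxyphenyl)-3-[(2S)-7-hydroxy-2-(5-hydroxy-2-methoxyphenyl)-3,4-dihydro-2H-chromen-6-yl]propylidene]-3-methoxycyclohexa-2,5-dien-1-one (not isolated) | COC1=CC(=O)C=CC1=CC[C@H](c1ccc(O)cc1)c1cc2c(cc1O)O[C@H](c1cc(O)ccc1OC)CC2 | intermediate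
15 | 4-[(3R)-3-(4-hydroxyphenyl)-3-[(2S)-7-hydroxy-2-(5-hydroxy-2-methoxyphenyl)-3,4-dihydro-2H-chromen-6-yl]propyl]-3-methoxyphenol | COc1cc(O)ccc1CC[C@H](c1ccc(O)cc1)c1cc2c(cc1O)O[C@H](c1cc(O)ccc1OC)CC2 | target

## Step count and risks

Total step count: 7. Longest linear sequence: 6 steps (1 → 3 → 5 → 6 → 12 → 13 → 15); step 4 is the only side branch.

Steps most likely to fail:

Step 5. The double ring closure is unprecedented as a single operation. The hexahydroxy substrate needs a partly polar solvent that weakens ion pairing. The free C–H between the two ring oxygens can trap a quinone methide of a second molecule. One catalyst antipode must also give S at the flavene carbon and R at the diarylmethine carbon together. Fallback: separate the two ring closures and give each its own catalyst antipode. Starting from 5, NaBH4 with CeCl3·7H2O in MeOH–THF at −78 °C reduces only the enone carbonyl (the doubly donor-substituted diaryl ketone is much less electrophilic) to the allylic alcohol ketone 4-[(E)-1-hydroxy-3-(5-hydroxy-2-methoxyphenyl)prop-2-enyl]-6-(4-hydroxybenzoyl)benzene-1,3-diol F1. The phosphoramide antipode that gives the S sense then cyclises it at −40 °C to the flavene ketone [(2S)-7-hydroxy-2-(5-hydroxy-2-methoxyphenyl)-2H-chromen-6-yl](4-hydroxyphenyl)methanone F2. NaBH4 in THF–EtOH at 0 °C reduces the remaining ketone and gives 10, now as an isolated compound, where the route is rejoined: 10, 8 and the separately chosen phosphoramide antipode give 12.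

Step 3. Bis-carbinol 6 can ionise on work-up (racemic flavene formation), can be over-reduced through quinone methides, and dissolves poorly in the medium step 5 needs. Fallback: mask the two phenols that are not hydrogen-bonded to a carbonyl before the reduction. Starting from 5, tBuMe2SiCl (2.2 equiv) and imidazole in DMF at 0 °C give the bis-silyl ether (E)-1-[5-[4-(tert-butyldimethylsilyloxy)benzoyl]-2,4-dihydroxyphenyl]-3-[5-(tert-butyldimethylsilyloxy)-2-methoxyphenyl]prop-2-en-1-one F3. NaBH4 in THF–EtOH gives the bis-silyl bis-carbinol F4, which dissolves in toluene and can be filtered through Et3N-washed silica. The double ring closure with 8 and the phosphoramide enantiomer chosen for step 5 is then run in toluene at −40 °C and gives the bis-silyl bis-chroman F5. Bu4NF buffered with AcOH in THF removes both silyl groups and gives 12, where the route is rejoined.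

Step 7. Hydride may not capture quinone methide 14 before it re-closes or oligomerises, and prolonged hot alkali can degrade the polyphenol. Fallback: intercept the quinone methide with a sulfur nucleophile and cut the C–S bond afterwards. Starting from 13, PhSH (5 equiv) and K2CO3 in degassed EtOH–H2O at 60 °C give, by 1,6-thia-Michael addition to 14, the ring-opened benzylic sulfide 4-[(3R)-3-(4-hydroxyphenyl)-3-[(2S)-7-hydroxy-2-(5-hydroxy-2-methoxyphenyl)-3,4-dihydro-2H-chromen-6-yl]-1-(phenylsulfanyl)propyl]-3-methoxyphenol F6. Raney Ni in EtOH at rt then removes sulfur and gives 15 directly.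

## Further compounds

F1 | step 5 | 4-[(E)-1-hydroxy-3-(5-hydroxy-2-methoxyphenyl)prop-2-enyl]-6-(4-hydroxybenzoyl)benzene-1,3-diol (carbinol carbon racemic) | COc1ccc(O)cc1/C=C/C(O)c1cc(C(=O)c2ccc(O)cc2)c(O)cc1O
F2 | step 5 | [(2S)-7-hydroxy-2-(5-hydroxy-2-methoxyphenyl)-2H-chromen-6-yl](4-hydroxyphenyl)methanone | O=C(c1ccc(O)cc1)c1cc2c(cc1O)O[C@H](c1cc(O)ccc1OC)C=C2
F3 | step 3 | (E)-1-[5-[4-(tert-butyldimethylsilyloxy)benzoyl]-2,4-dihydroxyphenyl]-3-[5-(tert-butyldimethylsilyloxy)-2-methoxyphenyl]prop-2-en-1-one | COc1ccc(O[Si](C)(C)C(C)(C)C)cc1/C=C/C(=O)c1cc(C(=O)c2ccc(O[Si](C)(C)C(C)(C)C)cc2)c(O)cc1O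
F4 | step 3 | 4-[(E)-3-[5-(tert-butyldimethylsilyloxy)-2-methoxyphenyl]-1-hydroxyprop-2-enyl]-6-[[4-(tert-butyldimethylsilyloxy)phenyl](hydroxy)methyl]benzene-1,3-diol (carbinol carbons racemic) | COc1ccc(O[Si](C)(C)C(C)(C)C)cc1/C=C/C(O)c1cc(C(O)c2ccc(O[Si](C)(C)C(C)(C)C)cc2)c(O)cc1O
F5 | step 3 | (2S,6R,8S)-6-[4-(tert-butyldimethylsilyloxy)phenyl]-2-[5-(tert-butyldimethylsilyloxy)-2-methoxyphenyl]-8-(4-hydroxy-2-methoxyphenyl)-7,8-dihydro-2H,6H-pyrano[3,2-g]chromene | COc1cc(O)ccc1[C@@H]1C[C@H](c2ccc(O[Si](C)(C)C(C)(C)C)cc2)c2cc3c(cc2O1)O[C@H](c2cc(O[Si](C)(C)C(C)(C)C)ccc2OC)C=C3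
F6 | step 7 | 4-[(3R)-3-(4-hydroxyphenyl)-3-[(2S)-7-hydroxy-2-(5-hydroxy-2-methoxyphenyl)-3,4-dihydro-2H-chromen-6-yl]-1-(phenylsulfanyl)propyl]-3-methoxyphenol (sulfur-bearing carbon undefined) | COc1cc(O)ccc1C(Sc1ccccc1)C[C@H](c1ccc(O)cc1)c1cc2c(cc1O)O[C@H](c1cc(O)ccc1OC)CC2
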